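**Retrosynthetic overview**
1. The target is a hydrated oxidative dimer of isoliquiritigenin, so all atoms come from 2,4-dihydroxyacetophenone 1 and 4-hydroxybenzaldehyde 2, condensed (through aldol 3) to chalcone 4.
2. Key disconnection: the C3–C4 bond and both ring C–O bonds are cut at once, back to two phenoxyl radicals 5 of chalcone 4 plus one molecule of water.
3. Forward: Cα–Cα' radical coupling gives meso bis(quinone methide) 6; water adds to one quinone methide (7) and the new benzylic alcohol closes 5-exo onto the other to give 8.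
4. Ring order: the tetrahydrofuran is the only ring made; it forms last, in the same flask as the C–C bond, and all four stereocentres are set there.
5. No protecting groups; two steps.

Assumption 1: the target descriptors, (2R,3R,4S,5S) with 2,3-trans, 3,4-cis, 4,5-trans substituents, describe a meso compound (mirror plane through O1 and the C3–C4 midpoint), so the "single enantiomer" is this one achiral diastereomer and only relative configuration must be controlled.
Assumption 2: the route has only two steps, so the closing list of weak points ranks step 2 twice (two independent failure modes, each with its own fallback) and step 1 once.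

**Step 1**
Reactants: 1 2,4-dihydroxyacetophenone; 2 4-hydroxybenzaldehyde
Product: 4 isoliquiritigenin, via aldol adduct 3 (not isolated)
Conditions: dry HCl (sat.) in abs. EtOH, 0 °C → rt, 24 h, dark
Reagents that add atoms: none
Why: Acid-catalysed Claisen–Schmidt (crossed aldol) condensation, in which the enol of 1 adds to protonated 2 and aldol 3 dehydrates through its p-hydroxybenzylic cation to the conjugated E-enone (thermodynamic geometry, no stereocentre); acid is used because base would turn 2 into an unreactive phenolate, so no protecting groups are needed.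

**Step 2**
Reactants: 4 isoliquiritigenin (two molecules)
Product: 8 meso-2,5-bis(4-hydroxyphenyl)-3,4-bis(2,4-dihydroxybenzoyl)tetrahydrofuran (target), via phenoxyl radical 5 (not isolated), via meso bis(quinone methide) 6 (not isolated), via hydroxy quinone methide 7 (not isolated)
Conditions: horseradish peroxidase (cat.), H2O2 (0.55 equiv, syringe pump, 3 h), degassed acetone/0.1 M acetate buffer pH 4.5 (1:3), 5 mM, Ar, dark, 20 °C; EtOAc extraction, Sephadex LH-20 then C18 HPLC
Reagents that add atoms: water, O
Why: Proposed new method: the peroxidase takes one electron and a proton from the 4-OH of 4 (the chelated acyl-resorcinol ring is a poor substrate) to give radical 5 with high spin density at the captodative Cα; two radicals couple Cα–Cα', and the dipole-cancelling antiparallel (centrosymmetric) encounter gives meso bis(quinone methide) 6, which fixes the cis-3,4 relationship; oxygen is then delivered to each quinone methide carbon from the side of the other half (first water, assisted by 5-exo participation of the neighbouring aroyl carbonyl, giving 7, then 5-exo-trig 1,6-addition of the new benzylic alcohol), which under allylic-strain control places each aryl trans to its adjacent aroyl group and gives the meso trans,cis,trans ring, so all four stereocentres are set here and no enantiocontrol is needed; O2 is excluded because 5 otherwise takes up dioxygen at Cα, and pH 4.5 protects the β-alkoxy ketone product from retro-oxa-Michael opening and C3/C4 epimerisation; the closest known reaction type is the peroxidase or one-electron 8–8' dehydrodimerisation of ferulate esters and 4-hydroxystilbenes in water, whose bis(quinone methides) are trapped by water as 2,5-diaryltetrahydrofurans.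

**Compound list**
1 | 2,4-dihydroxyacetophenone, 1-(2,4-dihydroxyphenyl)ethan-1-one | CC(=O)c1ccc(O)cc1O | starting material
2 | 4-hydroxybenzaldehyde | O=Cc1ccc(O)cc1 | starting material
3 | aldol adduct, 1-(2,4-dihydroxyphenyl)-3-hydroxy-3-(4-hydroxyphenyl)propan-1-one (racemic) | O=C(CC(O)c1ccc(O)cc1)c1ccc(O)cc1O | intermediate
4 | isoliquiritigenin, (E)-1-(2,4-dihydroxyphenyl)-3-(4-hydroxyphenyl)prop-2-en-1-one | O=C(/C=C/c1ccc(O)cc1)c1ccc(O)cc1O | intermediate
5 | 4-phenoxyl radical of 4 (spin delocalised to Cα) | [O]c1ccc(/C=C/C(=O)c2ccc(O)cc2O)cc1 | intermediate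
6 | meso bis(quinone methide), (2R,3S)-1,4-bis(2,4-dihydroxyphenyl)-2,3-bis[(4-oxocyclohexa-2,5-dien-1-ylidene)methyl]butane-1,4-dione | O=C(c1ccc(O)cc1O)[C@@H](C=C1C=CC(=O)C=C1)[C@@H](C=C1C=CC(=O)C=C1)C(=O)c1ccc(O)cc1O | intermediate
7 | hydroxy quinone methide, 1,4-bis(2,4-dihydroxyphenyl)-2-[hydroxy(4-hydroxyphenyl)methyl]-3-[(4-oxocyclohexa-2,5-dien-1-ylidene)methyl]butane-1,4-dione (racemic, one enantiomer drawn; both close to the same meso product) | O=C(c1ccc(O)cc1O)[C@@H]([C@@H](O)c1ccc(O)cc1)[C@H](C(=O)c1ccc(O)cc1O)C=C1C=CC(=O)C=C1 | intermediate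
8 | meso [(2R,3R,4S,5S)-2,5-bis(4-hydroxyphenyl)oxolane-3,4-diyl]bis[(2,4-dihydroxyphenyl)methanone]; 2,3-trans, 3,4-cis, 4,5-trans | O=C(c1ccc(O)cc1O)[C@@H]1[C@H](C(=O)c2ccc(O)cc2O)[C@@H](c2ccc(O)cc2)O[C@H]1c1ccc(O)cc1 | target

**Total step count:** 2. **Longest linear sequence:** 2.

**Steps most likely to fail**

(i) Step 2, site of coupling. Radical 5 can also couple through ring C-3 or the phenoxyl oxygen (benzofuran- and ether-type dimers). Intermediate 6 can be intercepted by a 2'-OH (flavanone closure) or tautomerise to the bis-benzylidene diketone. A realistic yield of 8 is about 10%.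
Fallback, setting out from 1 and returning at 8: condense 1 (HCl/EtOH as in step 1) with 3,5-di-tert-butyl-4-hydroxybenzaldehyde F1 to the hindered chalcone F2. Its phenoxyl radical (Ag2O, CH2Cl2, rt, Ar) is persistent, is blocked at ring carbon and oxygen, and dimerises only Cα–Cα' to an isolable bis(quinone methide). The meso tetra-tert-butyl bis(quinone methide) F3 is separated by crystallisation. TsOH·H2O in wet THF hydrates and cyclises it to the tetra-tert-butyl tetrahydrofuran F4. AlCl3 in toluene/MeNO2 at 50 °C (retro-Friedel–Crafts transfer of tert-butyl to toluene) then gives 8.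

(ii) Step 2, diastereoselectivity. Free radical coupling is expected to give meso and dl dimers in comparable amounts; the dl dimer leads to the 3,4-trans isomer. If water adds directly in the Felkin sense instead of through carbonyl assistance, the 2,3-cis epimer also forms.
Fallback, setting out from 4 and returning at 6: H2, Pd/C, EtOAc gives the dihydrochalcone davidigenin F5. MOMCl/NaH in DMF gives tris-MOM davidigenin F6. LDA, THF, −78 °C then CuCl2 couples the ketone enolate α–α' to 1,4-diketones that are configurationally stable and separable at this oxidation level. The meso hexa-MOM diketone F7 is isolated by chromatography and deprotected (2 M HCl in MeOH, rt) to the meso hexaphenol diketone F8. DDQ (2.1 equiv) in dioxane/H2O oxidises both p-hydroxybenzyl groups to quinone methides, which is compound 6, with C3/C4 already fixed before the ring closes via 7 to 8. This fallback fixes only C3/C4; the water-derived centre is set as in step 2.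

(iii) Step 1. The unprotected condensation may stall or partly cyclise to the flavanone.
Fallback, setting out from 1 and 2 and returning at 4: MOMCl/K2CO3 in acetone protects only the non-chelated 4-OH of 1, giving 2-hydroxy-4-(methoxymethoxy)acetophenone F9. MOMCl/DIPEA converts 2 into 4-(methoxymethoxy)benzaldehyde F10. Base-mediated Claisen–Schmidt condensation (KOH, EtOH, rt) gives the bis-MOM chalcone F11. 3 M HCl in MeOH at 50 °C removes both MOM groups to give 4.

**Further compounds**
F1 | step 2 | 3,5-di-tert-butyl-4-hydroxybenzaldehyde | O=Cc1cc(C(C)(C)C)c(O)c(C(C)(C)C)c1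
F2 | step 2 | (E)-3-(3,5-di-tert-butyl-4-hydroxyphenyl)-1-(2,4-dihydroxyphenyl)prop-2-en-1-one | O=C(/C=C/c1cc(C(C)(C)C)c(O)c(C(C)(C)C)c1)c1ccc(O)cc1O
F3 | step 2 | meso-1,4-bis(2,4-dihydroxyphenyl)-2,3-bis[(3,5-di-tert-butyl-4-oxocyclohexa-2,5-dien-1-ylidene)methyl]butane-1,4-dione | O=C(c1ccc(O)cc1O)[C@@H](C=C1C=C(C(C)(C)C)C(=O)C(C(C)(C)C)=C1)[C@@H](C=C1C=C(C(C)(C)C)C(=O)C(C(C)(C)C)=C1)C(=O)c1ccc(O)cc1O
F4 | step 2 | meso-2,5-bis(3,5-di-tert-butyl-4-hydroxyphenyl)-3,4-bis(2,4-dihydroxybenzoyl)tetrahydrofuran (2,3-trans, 3,4-cis, 4,5-trans) | O=C(c1ccc(O)cc1O)[C@@H]1[C@H](C(=O)c2ccc(O)cc2O)[C@@H](c2cc(C(C)(C)C)c(O)c(C(C)(C)C)c2)O[C@H]1c1cc(C(C)(C)C)c(O)c(C(C)(C)C)c1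
F5 | step 2 | davidigenin, 1-(2,4-dihydroxyphenyl)-3-(4-hydroxyphenyl)propan-1-one | O=C(CCc1ccc(O)cc1)c1ccc(O)cc1O
F6 | step 2 | 1-[2,4-bis(methoxymethoxy)phenyl]-3-[4-(methoxymethoxy)phenyl]propan-1-one | O=C(CCc1ccc(OCOC)cc1)c1ccc(OCOC)cc1OCOC
F7 | step 2 | meso-1,4-bis[2,4-bis(methoxymethoxy)phenyl]-2,3-bis[4-(methoxymethoxy)benzyl]butane-1,4-dione | O=C(c1ccc(OCOC)cc1OCOC)[C@@H](Cc1ccc(OCOC)cc1)[C@@H](Cc1ccc(OCOC)cc1)C(=O)c1ccc(OCOC)cc1OCOC
F8 | step 2 | meso-1,4-bis(2,4-dihydroxyphenyl)-2,3-bis(4-hydroxybenzyl)butane-1,4-dione | O=C(c1ccc(O)cc1O)[C@@H](Cc1ccc(O)cc1)[C@@H](Cc1ccc(O)cc1)C(=O)c1ccc(O)cc1O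
F9 | step 1 | 1-[2-hydroxy-4-(methoxymethoxy)phenyl]ethan-1-one | CC(=O)c1ccc(OCOC)cc1O
F10 | step 1 | 4-(methoxymethoxy)benzaldehyde | O=Cc1ccc(OCOC)cc1
F11 | step 1 | (E)-1-[2-hydroxy-4-(methoxymethoxy)phenyl]-3-[4-(methoxymethoxy)phenyl]prop-2-en-1-one | O=C(/C=C/c1ccc(OCOC)cc1)c1ccc(OCOC)cc1O
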